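5 questions stand here, and one reckoning serves them.

    reagent + free catalyst → catalyst intermediate A (k1 = 0.351 M⁻¹ s⁻¹)
    catalyst intermediate A → by-product + catalyst intermediate B (k2 = 0.0233 s⁻¹)
    substrate + catalyst intermediate B → catalyst intermediate C (k3 = 0.923 M⁻¹ s⁻¹)
    catalyst intermediate C → free catalyst + target (k4 = 0.262 s⁻¹)
    free catalyst + target ⇌ idle complex (K5 = 7.8 M⁻¹, k5 = 0.0197 M⁻¹ s⁻¹)

in all of them: free catalyst 1.2 mol%
- north-east: substrate 0.050 M; reagent 3.00 equiv; time 1.0 h; a closed flask charged with all of it at once and left for 1.0 h
- north: substrate 0.050 M (fed, over 1.00 h); reagent 3.00 equiv; time 1.0 h; a stirred flask in which substrate is dosed at a steady rate over 1.00 h without added volume, worked up at 1.0 h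
- south: substrate 0.050 M; reagent 3.00 equiv (fed, over 1.00 h); time 1.0 h; all but reagent at the start; reagent goes in evenly over 1.00 h, the run ends at 1.0 h
- south-east: substrate 0.050 M; reagent 3.00 equiv; one stirred flow tank at steady state, fed with the mixture as stated, mean residence time 1.0 h

1. the set-up with the highest amount of target at the outlet or at the end, in percent of the substrate put in ("none" if the first two lie within 2 percentage points) (north-east / north / south / south-east / none)
2. amount of target at the outlet or at the end, in percent of the substrate put in, north-east
3. amount of target at the outlet or at the end, in percent of the substrate put in, north
4. amount of target at the outlet or at the end, in percent of the substrate put in, south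
5. amount of target at the outlet or at the end, in percent of the substrate put in, south-east

- for target the idle complex is counted in
- the stated concentrations are those of everything mixed, before any reaction; amounts are the same in each set-up
- the feed brings no volume worth counting
- run time (north-east): 1.0 h

Freeze what moves slowly: the catalyst loading stays fixed, and substrate and reagent can be held at suitable values. Then define the cycle time τ, the sum of the waits of one catalyst turn at the concentrations present: the reciprocals of the two pseudo-first-order rates of capture by reagent and by substrate, plus the lifetimes of catalyst intermediates A and C. At the charge, 87.4 s, and the breakdown of intermediate A is the longest wait at 42.9 s. You get target, in percent of substrate, as loading times run time over τ, which gives 49.4% at frozen charge values. I leave out the idle complex: with target at that figure, the equilibrium constant of step 5 times its concentration is 0.193, so an idle complex at equilibrium with free catalyst adds that fraction of the wait for capture by reagent, 3.66 s, which is smaller than τ.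

Now compare north-east with north, which has the same amounts but doses its substrate. In north-east, with hour-mean concentrations at half that conversion, the substrate wait is 28.8 s, τ becomes 96.2 s, and the yield is 44.9%. In north, the substrate stock climbs from zero, so its mean is half of what remains at the end. Trying a third conversion gives a substrate wait of 65.0 s, τ of 132 s, and a yield of 32.8%, which is consistent with the trial. North therefore ends lower because its substrate wait is longer.

The forecast chose north-east, with 43.8% for north-east, 31% for north, 32.5% for south and 39.8% for south-east, on the ground that the outcome depends on “keeping both the reagent and substrate concentrations high for the whole hour”. My two figures lie above its values for those flasks.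

The simulation gives 44.0% for north-east, 31.4% for north, 32.6% for south and 39.7% for south-east, so north-east is best.

In north-east, the cycle turned through the hour while substrate fell to 56.0% of its charge, and τ at that end point reads 108 s. In south-east, the catalyst turned at one steady state with reagent at 0.130 M and substrate at 60.3% of its charge, where τ reads 105 s, so loading times residence time over τ gives 41.3%, and that tank delivers 39.7%.

Its constants stand for no real mixture.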